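**Retrosynthetic overview**
1. Target ⇒ one acyclic Knoevenagel adduct: both pyranone rings are opened at their O–C bonds (ring C at O1–C2, ring D at O–CMe2). A single flask then closes ring C by a catalytic asymmetric oxa-Michael addition (sets C2), and acid removes the activating ester and all MOM groups and closes ring D.
2. Knoevenagel adduct ⇒ ring A β-keto ester + ring B aldehyde (C2–C3 bond).
3. Ring B aldehyde ⇒ a bought iodovanillin: the ring D carbons arrive as a senecioyl ketone by carbonylative Suzuki coupling at the iodide, and the neighbouring phenol stays a MOM ether so ring D cannot close early.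
4. Ring A β-keto ester ⇒ a bought phloroglucinol carboxylic ester by crossed Claisen condensation.
5. Ring order: rings A and B are bought; ring C, then ring D, both in the last step.

Assumption: the quinidine-derived thiourea is taken to give the (2S) series; if the first run (CD, rotation) shows (2R), its commercial quinine-derived pseudoenantiomer N-[3,5-bis(trifluoromethyl)phenyl]-N'-[(8α,9S)-6'-methoxycinchonan-9-yl]thiourea is used in step 7 and nothing else changes.

**Route**

Step 1
Reactants: 1 5-iodovanillin (4-hydroxy-3-iodo-5-methoxybenzaldehyde)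
Product: 2 3,4-dihydroxy-5-iodobenzaldehyde
Conditions: BBr3 (3 equiv), CH2Cl2, −78 to 23 °C; then H2O
Reagents that add atoms: none
Why: BBr3 cleavage of the aryl methyl ether (Lewis-acid demethylation) replaces the only acid-stable O-substituent of ring B by a free phenol while the aldehyde and the aryl iodide are left alone.

Step 2
Reactants: 2 3,4-dihydroxy-5-iodobenzaldehyde
Product: 3 3-iodo-4,5-bis(methoxymethoxy)benzaldehyde
Conditions: MOMCl (2.6 equiv), K2CO3 (3 equiv), acetone, 23 °C
Reagents that add atoms: chloromethyl methyl ether, COCCl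
Why: Base-mediated O-alkylation (MOM acetal protection) masks both phenols for the Pd and amine steps and blocks the oxygen next to iodine, so the ketone installed next cannot cyclise before the last step.

Step 3
Reactants: 3 3-iodo-4,5-bis(methoxymethoxy)benzaldehyde; 4 2-methylprop-1-enylboronic acid pinacol ester (4,4,5,5-tetramethyl-2-(2-methylprop-1-en-1-yl)-1,3,2-dioxaborolane)
Product: 5 3,4-bis(methoxymethoxy)-5-(3-methylbut-2-enoyl)benzaldehyde
Conditions: Pd(dppf)Cl2 (5 mol%), K2CO3 (3 equiv), H2O (3 equiv), CO (1 atm), anisole, 80 °C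
Reagents that add atoms: carbon monoxide, [C-]#[O+]
Why: Carbonylative Suzuki–Miyaura coupling: CO insertion into the aryl–palladium bond of the electron-rich ortho-alkoxy aryl iodide outruns direct transmetalation, and the acylpalladium is captured by the alkenylboronate to give the aryl senecioyl ketone without touching the aldehyde.

Step 4
Reactants: 6 methyl 2,4,6-trihydroxybenzoate
Product: 7 methyl 2-hydroxy-4,6-bis(methoxymethoxy)benzoate
Conditions: MOMCl (2.2 equiv), K2CO3 (2.5 equiv), acetone, 0 to 23 °C
Reagents that add atoms: chloromethyl methyl ether, COCCl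
Why: Chemoselective MOM protection: the 4-OH and one ortho OH are alkylated, while the ortho OH hydrogen-bonded to the ester carbonyl stays free as the future ring C nucleophile.

Step 5
Reactants: 7 methyl 2-hydroxy-4,6-bis(methoxymethoxy)benzoate; 8 tert-butyl acetate
Product: 9 tert-butyl 3-[2-hydroxy-4,6-bis(methoxymethoxy)phenyl]-3-oxopropanoate
Conditions: LiN(i-Pr)2 (4.5 equiv), 8 (4.5 equiv), THF, −78 to 0 °C; then AcOH
Reagents that add atoms: none
Why: Crossed Claisen condensation: excess lithium enolate of 8 first deprotonates the phenol and then acylates at the methyl ester, the product is shielded as its enolate, and the bulky tert-butyl ester prevents lactonisation to a 4-hydroxycoumarin.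

Step 6
Reactants: 5 3,4-bis(methoxymethoxy)-5-(3-methylbut-2-enoyl)benzaldehyde; 9 tert-butyl 3-[2-hydroxy-4,6-bis(methoxymethoxy)phenyl]-3-oxopropanoate
Product: 10 tert-butyl 2-[2-hydroxy-4,6-bis(methoxymethoxy)benzoyl]-3-[3,4-bis(methoxymethoxy)-5-(3-methylbut-2-enoyl)phenyl]prop-2-enoate (E/Z mixture)
Conditions: piperidine (10 mol%), AcOH (10 mol%), 4 Å molecular sieves, toluene, 23 °C
Reagents that add atoms: none
Why: Knoevenagel condensation of the active methylene of 9 with the unhindered aldehyde of 5 under buffered amine catalysis at room temperature gives the doubly activated alkene (used as the E/Z mixture) while the hydrogen-bonded ring A phenol does not yet add.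

Step 7
Reactants: 10 tert-butyl 2-[2-hydroxy-4,6-bis(methoxymethoxy)benzoyl]-3-[3,4-bis(methoxymethoxy)-5-(3-methylbut-2-enoyl)phenyl]prop-2-enoate
Product: 13 (2S)-5,7-dihydroxy-2-(8-hydroxy-2,2-dimethyl-4-oxochroman-6-yl)chroman-4-one, via flavanone tert-butyl ester 11 (not isolated), via ring-D-open flavanone 12 (not isolated)
Conditions: N-[3,5-bis(trifluoromethyl)phenyl]-N'-[(9R)-6'-methoxycinchonan-9-yl]thiourea (10 mol%), toluene, −25 °C; then TsOH·H2O (3 equiv), MeOH (20 equiv), 80 °C; recrystallise to ≥99% ee
Reagents that add atoms: none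
Why: Enantioselective intramolecular oxa-Michael addition under bifunctional thiourea–amine catalysis (the thiourea hydrogen-bonds the β-keto ester, the quinuclidine guides the ring A phenol onto one face of the doubly activated alkene, closing ring C and setting C2 as S), after which acid cleaves the tert-butyl ester (decarboxylation) and all four MOM acetals (trapped by MeOH) so that the freed ring B phenol closes ring D by a second, acid-catalysed 6-endo oxa-Michael addition onto the senecioyl ketone, while C2, not enolisable, keeps its configuration.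

**Compound list**
1 | 5-iodovanillin (4-hydroxy-3-iodo-5-methoxybenzaldehyde) | COc1cc(C=O)cc(I)c1O | starting material
2 | 3,4-dihydroxy-5-iodobenzaldehyde | O=Cc1cc(O)c(O)c(I)c1 | intermediate
3 | 3-iodo-4,5-bis(methoxymethoxy)benzaldehyde | COCOc1cc(C=O)cc(I)c1OCOC | intermediate
4 | 4,4,5,5-tetramethyl-2-(2-methylprop-1-en-1-yl)-1,3,2-dioxaborolane | CC(C)=CB1OC(C)(C)C(C)(C)O1 | starting material
5 | 3,4-bis(methoxymethoxy)-5-(3-methylbut-2-enoyl)benzaldehyde | CC(C)=CC(=O)c1cc(C=O)cc(OCOC)c1OCOC | intermediate
6 | methyl 2,4,6-trihydroxybenzoate | COC(=O)c1c(O)cc(O)cc1O | starting material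
7 | methyl 2-hydroxy-4,6-bis(methoxymethoxy)benzoate | COC(=O)c1c(O)cc(OCOC)cc1OCOC | intermediate
8 | tert-butyl acetate | CC(=O)OC(C)(C)C | starting material
9 | tert-butyl 3-[2-hydroxy-4,6-bis(methoxymethoxy)phenyl]-3-oxopropanoate | CC(C)(C)OC(=O)CC(=O)c1c(O)cc(OCOC)cc1OCOC | intermediate
10 | tert-butyl 2-[2-hydroxy-4,6-bis(methoxymethoxy)benzoyl]-3-[3,4-bis(methoxymethoxy)-5-(3-methylbut-2-enoyl)phenyl]prop-2-enoate (E/Z mixture, no stereocentre) | CC(C)=CC(=O)c1cc(C=C(C(=O)OC(C)(C)C)C(=O)c2c(O)cc(OCOC)cc2OCOC)cc(OCOC)c1OCOC | intermediate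
11 | tert-butyl (2S)-2-[3,4-bis(methoxymethoxy)-5-(3-methylbut-2-enoyl)phenyl]-5,7-bis(methoxymethoxy)-4-oxochromane-3-carboxylate (C3 epimers and enol interconvert) | CC(C)=CC(=O)c1cc([C@@H]2C(C(=O)OC(C)(C)C)C(=O)c3c(OCOC)cc(OCOC)cc3O2)cc(OCOC)c1OCOC | intermediate
12 | (2S)-2-[3,4-dihydroxy-5-(3-methylbut-2-enoyl)phenyl]-5,7-dihydroxychroman-4-one | CC(C)=CC(=O)c1cc([C@@H]2CC(=O)c3c(O)cc(O)cc3O2)cc(O)c1O | intermediate
13 | (2S)-5,7-dihydroxy-2-(8-hydroxy-2,2-dimethyl-4-oxochroman-6-yl)chroman-4-one | CC1(C)CC(=O)c2cc([C@@H]3CC(=O)c4c(O)cc(O)cc4O3)cc(O)c2O1 | target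

**Step count**
Total steps: 7. Longest linear sequence: 5 (steps 1, 2, 3, 6, 7).

**Three steps most likely to fail**

Step 7 (highest risk). The thiourea catalysis is established for 2-hydroxyaryl alkylidene β-keto esters, but not for a ring A with a second ortho oxygen or for so crowded a ring B, so the ee may fall short. The acid stage also has to do four jobs cleanly. Fallback: setting out from 10, the chiral catalyst is left out, and TsOH·H2O with MeOH in toluene at 80 °C closes both rings without facial control to give the racemic flavanone F1. Preparative chiral SFC (amylose tris(3,5-dimethylphenylcarbamate) phase, CO2/MeOH) then delivers the (2S)-enantiomer. The unwanted (2R)-flavanone F2 is racemised back to F1 by ring C opening and reclosure (NaOAc, EtOH, reflux) and resubmitted. The route is rejoined at 13.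

Step 3. Direct Suzuki coupling without CO uptake, or slow transmetalation of the hindered alkenylboronate, would cut the yield of the enone. Fallback: setting out from 3, Sonogashira coupling with 2-methylbut-3-yn-2-ol (Pd(PPh3)2Cl2, CuI, Et3N, THF, 23 °C) gives the propargylic alcohol F3. A Meyer–Schuster rearrangement under neutral catalysis (VO(OSiPh3)3, xylene, 140 °C) then moves the oxygen to the aryl-bearing carbon and gives the same senecioyl ketone. The route is rejoined at 5.

Step 5. The ester of 7 is flanked by two ortho oxygens and carries a phenoxide under the reaction conditions, so enolate addition may stall. Fallback: setting out from 7, saponification (KOH, MeOH/H2O, 60 °C) gives the benzoic acid F4. 1,1'-Carbonyldiimidazole (THF, 23 °C) turns it into the acyl imidazole F5, and decarboxylative acylation of Mg(O2CCH2CO2t-Bu)2 (THF, 23 °C, Masamune–Brooks) gives the β-keto ester. The route is rejoined at 9.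

**Further compounds**
F1 | step 7 | racemic 5,7-dihydroxy-2-(8-hydroxy-2,2-dimethyl-4-oxochroman-6-yl)chroman-4-one | CC1(C)CC(=O)c2cc(C3CC(=O)c4c(O)cc(O)cc4O3)cc(O)c2O1
F2 | step 7 | (2R)-5,7-dihydroxy-2-(8-hydroxy-2,2-dimethyl-4-oxochroman-6-yl)chroman-4-one | CC1(C)CC(=O)c2cc([C@H]3CC(=O)c4c(O)cc(O)cc4O3)cc(O)c2O1
F3 | step 3 | 3-(3-hydroxy-3-methylbut-1-yn-1-yl)-4,5-bis(methoxymethoxy)benzaldehyde | CC(C)(O)C#Cc1cc(C=O)cc(OCOC)c1OCOC
F4 | step 5 | 2-hydroxy-4,6-bis(methoxymethoxy)benzoic acid | OC(=O)c1c(O)cc(OCOC)cc1OCOC
F5 | step 5 | 1-[2-hydroxy-4,6-bis(methoxymethoxy)benzoyl]imidazole | O=C(c1c(O)cc(OCOC)cc1OCOC)n1ccnc1
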